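## Retrosynthetic overview

1. The strategy rests on the 1,2-dioxane ring O1–O2–C3–C4–C5–C6 being a cyclic peroxyhemiketal: C3 is a masked ketone, C4 its α-carbon, C5–C6 a former C=C, O1–O2 a molecule of O2, and the C4–H can stand where a carboxyl group was.
2. Key disconnection: C4–C5, C6–O1 and O2–C3 are formed in one flask by Mn(OAc)3 (trivalent manganese)-mediated aerobic annulation of a 2-methyl β-keto tert-butyl ester, the 1,1-disubstituted tail alkene and O2; this closes the only ring.
3. The alkene derives from (R)-citronellal (side-chain stereocentre from the chiral pool; ozonolysis, Wittig extension with the 5-phenylpentyl ylide, hydrogenation, methylenation). The keto ester derives from a crossed Claisen condensation and carries the future CH2CO2H as CH2CH2OSi.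
4. After the ring: the C4 ester is cleaved and CO2 lost, the silyl ether is removed, the diastereomers are separated, and CH2OH is oxidised to CO2H.

Key step: step 10

Remark on the chemistry: C6 is created by O2 capture of an acyclic radical and cannot be controlled in this strategy, and the C4/C6 relationship is only weakly biased at equilibrium (equatorial decyl chain versus equatorial methyl at C6). The (3S,4R,6S) isomer is therefore isolated by chromatography at the diol stage; its C3,C4-bis-epimer of the same 6S series can be re-equilibrated with acid and recycled, while the 6R series is lost.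

## Route

Step 1
Reactants: 1 (R)-citronellal [(3R)-3,7-dimethyloct-6-enal]
Product: 2 (4R)-4,8-dimethylnon-7-en-2-ol (both C2 epimers)
Conditions: MeMgBr, Et2O, 0 °C; aq. NH4Cl
Reagents that add atoms: methylmagnesium bromide, C[Mg]Br
Why: Grignard 1,2-addition to the aldehyde; the new carbinol centre forms as both epimers, which is immaterial because it is oxidised in step 2, and the methyl-bearing stereocentre is β to the carbonyl and cannot epimerise.

Step 2
Reactants: 2 (4R)-4,8-dimethylnon-7-en-2-ol
Product: 3 (4R)-4,8-dimethylnon-7-en-2-one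
Conditions: Dess–Martin periodinane, CH2Cl2, rt
Reagents that add atoms: none
Why: Dess–Martin oxidation of a secondary alcohol to the methyl ketone, which leaves the trisubstituted alkene and the β-stereocentre untouched.

Step 3
Reactants: 3 (4R)-4,8-dimethylnon-7-en-2-one
Product: 4 (4R)-4-methyl-6-oxoheptanal
Conditions: O3, CH2Cl2, −78 °C; then Me2S, −78 °C → rt; used crude
Reagents that add atoms: ozone, [O-][O+]=O
Why: Ozonolysis with reductive work-up (Criegee mechanism) cleaves the only C=C to the aldehyde and acetone, the ketone being inert to ozone.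

Step 4
Reactants: 5 (5-bromopentyl)benzene
Product: 6 triphenyl(5-phenylpentyl)phosphonium bromide
Conditions: PPh3, MeCN, reflux
Reagents that add atoms: triphenylphosphine, c1ccc(cc1)P(c1ccccc1)c1ccccc1
Why: SN2 quaternisation of triphenylphosphine by a primary alkyl bromide.

Step 5
Reactants: 6 triphenyl(5-phenylpentyl)phosphonium bromide; 4 (4R)-4-methyl-6-oxoheptanal
Product: 8 (4R,7Z)-4-methyl-12-phenyldodec-7-en-2-one, via phosphonium ylide 7 (not isolated)
Conditions: 6 (1.15 equiv), NaN(SiMe3)2 (1.1 equiv), THF, 0 °C; then 4, −78 °C → rt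
Reagents that add atoms: none
Why: Wittig olefination in which the non-stabilised ylide, kept free of excess base, should react at −78 °C with the aldehyde far faster than with the methyl ketone; the mainly Z geometry is erased in step 6.

Step 6
Reactants: 8 (4R,7Z)-4-methyl-12-phenyldodec-7-en-2-one
Product: 9 (4R)-4-methyl-12-phenyldodecan-2-one
Conditions: H2 (1 atm), 10% Pd/C, EtOAc, rt
Reagents that add atoms: none
Why: Heterogeneous catalytic hydrogenation of the disubstituted alkene; under these mild conditions the ketone and the phenyl ring should not be reduced.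

Step 7
Reactants: 9 (4R)-4-methyl-12-phenyldodecan-2-one
Product: 10 (4R)-2,4-dimethyl-12-phenyldodec-1-ene
Conditions: MePPh3Br, KOtBu, THF, 0 °C → rt
Reagents that add atoms: methyltriphenylphosphonium bromide, C[P+](c1ccccc1)(c1ccccc1)c1ccccc1.[Br-]
Why: Wittig methylenation of the methyl ketone; the stereocentre is β to the carbonyl and is not affected by enolisation.

Step 8
Reactants: 11 methyl 3-hydroxypropanoate
Product: 12 methyl 3-[(tert-butyldiphenylsilyl)oxy]propanoate
Conditions: TBDPSCl, imidazole, CH2Cl2, 0 °C → rt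
Reagents that add atoms: tert-butyl(chloro)diphenylsilane, CC(C)(C)[Si](Cl)(c1ccccc1)c1ccccc1
Why: Imidazole-promoted silylation of the primary alcohol, giving an ether that should survive AcOH and TFA later.

Step 9
Reactants: 13 tert-butyl propanoate; 12 methyl 3-[(tert-butyldiphenylsilyl)oxy]propanoate
Product: 15 tert-butyl 5-[(tert-butyldiphenylsilyl)oxy]-2-methyl-3-oxopentanoate (racemic at C2), via lithium enolate 14 (not isolated)
Conditions: 13 (2.2 equiv), LiN(iPr)2 (2.2 equiv), THF, −78 °C; then 12, −78 → −30 °C; aq. NH4Cl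
Reagents that add atoms: none
Why: Crossed Claisen condensation in which the tert-butyl ester enolate acylates on the methyl ester and the second equivalent of enolate deprotonates the β-keto ester product, which drives the reaction and shields the new ketone; C2 is racemic and is destroyed later.

Step 10
Reactants: 15 tert-butyl 5-[(tert-butyldiphenylsilyl)oxy]-2-methyl-3-oxopentanoate; 10 (4R)-2,4-dimethyl-12-phenyldodec-1-ene
Product: 16 tert-butyl 3-{2-[(tert-butyldiphenylsilyl)oxy]ethyl}-3-hydroxy-4,6-dimethyl-6-[(2R)-2-methyl-10-phenyldecyl]-1,2-dioxane-4-carboxylate (diastereomer mixture at C3/C4/C6)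
Conditions: 10 (1 equiv), 15 (2 equiv), Mn(OAc)3·2H2O (0.5 equiv), O2 (1 atm), AcOH/EtOAc, 23 °C
Reagents that add atoms: dioxygen, O=O
Why: Mn(OAc)3 (trivalent manganese) oxidises the enol of 15 at its only 1,3-dicarbonyl C–H to an electrophilic tertiary C4 radical, which adds to the CH2 terminus of 10 (C4–C5); the resulting tertiary C6 radical captures O2 (C6–O1), and the peroxyl radical is reduced to the hydroperoxide by Mn(OAc)2 (divalent manganese), which returns trivalent manganese and lets the metal turn over. The hydroperoxide oxygen then adds to the C3 ketone in a 6-exo-trig hemiketalisation (O2–C3), which closes the 1,2-dioxane ring. The closest known reaction is the Mn(OAc)3/O2 peroxycyclisation of 1,3-dicarbonyl compounds with 1,1-disubstituted alkenes to 1,2-dioxan-3-ols. C6 arises from O2 capture by an acyclic radical with no facial control and is fixed from here on as both epimers; the quaternary C4 is set without control but is reset in step 11; C3 is under thermodynamic (anomeric) control through ring–chain tautomerism. The step needs regioselective addition to the alkene CH2 (polarity match of the electrophilic radical with the electron-rich alkene, and sterics) and O2 capture that outruns oxidation of the C6 radical to a cation (O2 saturation, sub-stoichiometric manganese); the tert-butyl ester, the silyl ether and the benzylic CH2 should be inert in AcOH at 23 °C.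

Step 11
Reactants: 16 tert-butyl 3-{2-[(tert-butyldiphenylsilyl)oxy]ethyl}-3-hydroxy-4,6-dimethyl-6-[(2R)-2-methyl-10-phenyldecyl]-1,2-dioxane-4-carboxylate
Product: 18 3-{2-[(tert-butyldiphenylsilyl)oxy]ethyl}-4,6-dimethyl-6-[(2R)-2-methyl-10-phenyldecyl]-1,2-dioxan-3-ol (four diastereomers), via carboxylic acid 17 (not isolated)
Conditions: TFA/CH2Cl2 (1:4), 0 °C → rt; concentrate; toluene, 45 °C; aq. NaHCO3 wash
Reagents that add atoms: none
Why: Proposed new method: TFA acidolysis of the tert-butyl ester (loss of 2-methylpropene) is standard, and the proposal is that the liberated acid 17, a β-keto acid masked as its cyclic peroxyhemiketal, loses CO2 either through the acid-opened hydroperoxy ketone tautomer (six-membered transition state of β-keto acid decarboxylation) or by decarboxylative elimination from the C3 peroxycarbenium ion, the C3=C4 enol then ketonising and re-closing with C4–H and C3–OH set under thermodynamic control while C6 is untouched; the closest known reactions are the decarboxylation of 2,2-disubstituted β-keto acids and of lactol-masked β-keto acids.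

Step 12
Reactants: 18 3-{2-[(tert-butyldiphenylsilyl)oxy]ethyl}-4,6-dimethyl-6-[(2R)-2-methyl-10-phenyldecyl]-1,2-dioxan-3-ol
Product: 19 (3S,4R,6S)-3-(2-hydroxyethyl)-4,6-dimethyl-6-[(2R)-2-methyl-10-phenyldecyl]-1,2-dioxan-3-ol (single diastereomer after separation)
Conditions: HF·pyridine, pyridine, THF, 0 °C → rt; preparative HPLC on silica
Reagents that add atoms: none
Why: Fluoride-mediated cleavage of the primary silyl ether under buffered, non-basic conditions that should leave the peroxide and the hemiketal intact, followed by separation of the four diastereomers; the wanted isomer is the chair with the C3 and C4 carbon substituents and the C6 decyl chain equatorial and the C3–OH axial.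

Step 13
Reactants: 19 (3S,4R,6S)-3-(2-hydroxyethyl)-4,6-dimethyl-6-[(2R)-2-methyl-10-phenyldecyl]-1,2-dioxan-3-ol
Product: 21 2-[(3S,4R,6S)-3-hydroxy-4,6-dimethyl-6-[(2R)-2-methyl-10-phenyldecyl]-1,2-dioxan-3-yl]acetic acid (target), via aldehyde 20 (not isolated)
Conditions: TEMPO (0.2 equiv), PhI(OAc)2 (2.4 equiv), MeCN/pH 7 phosphate buffer (1:1), 0 °C → rt; reversed-phase HPLC
Reagents that add atoms: water, O
Why: TEMPO/PhI(OAc)2 oxidation of the primary alcohol in aqueous MeCN (oxoammonium oxidation to the aldehyde, hydration, second oxidation to the acid; Epp–Widlanski conditions), chemoselective because the only other hydroxyl is the tertiary hemiketal, with the near-neutral buffer chosen so that C4 should not epimerise and the O–O bond is not touched.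

## Compound list

1 | (R)-citronellal, (3R)-3,7-dimethyloct-6-enal | C[C@H](CCC=C(C)C)CC=O | starting material
2 | (4R)-4,8-dimethylnon-7-en-2-ol (C2 epimers) | C[C@H](CCC=C(C)C)CC(C)O | intermediate
3 | (4R)-4,8-dimethylnon-7-en-2-one | C[C@H](CCC=C(C)C)CC(C)=O | intermediate
4 | (4R)-4-methyl-6-oxoheptanal | C[C@H](CCC=O)CC(C)=O | intermediate
5 | (5-bromopentyl)benzene | BrCCCCCc1ccccc1 | starting material
6 | triphenyl(5-phenylpentyl)phosphonium bromide | [Br-].c1ccc(CCCCC[P+](c2ccccc2)(c2ccccc2)c2ccccc2)cc1 | intermediate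
7 | triphenyl(5-phenylpentylidene)phosphorane (ylide) | c1ccc(CCCCC=P(c2ccccc2)(c2ccccc2)c2ccccc2)cc1 | intermediate
8 | (4R,7Z)-4-methyl-12-phenyldodec-7-en-2-one | C[C@H](CC/C=C\CCCCc1ccccc1)CC(C)=O | intermediate
9 | (4R)-4-methyl-12-phenyldodecan-2-one | C[C@H](CCCCCCCCc1ccccc1)CC(C)=O | intermediate
10 | (4R)-2,4-dimethyl-12-phenyldodec-1-ene | C[C@H](CCCCCCCCc1ccccc1)CC(C)=C | intermediate
11 | methyl 3-hydroxypropanoate | OCCC(=O)OC | starting material
12 | methyl 3-[(tert-butyldiphenylsilyl)oxy]propanoate | COC(=O)CCO[Si](c1ccccc1)(c1ccccc1)C(C)(C)C | intermediate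
13 | tert-butyl propanoate | CCC(=O)OC(C)(C)C | starting material
14 | lithium enolate of tert-butyl propanoate | [Li+].CC=C([O-])OC(C)(C)C | intermediate
15 | tert-butyl 5-[(tert-butyldiphenylsilyl)oxy]-2-methyl-3-oxopentanoate (racemic) | CC(C(=O)CCO[Si](c1ccccc1)(c1ccccc1)C(C)(C)C)C(=O)OC(C)(C)C | intermediate
16 | tert-butyl 3-{2-[(tert-butyldiphenylsilyl)oxy]ethyl}-3-hydroxy-4,6-dimethyl-6-[(2R)-2-methyl-10-phenyldecyl]-1,2-dioxane-4-carboxylate (mixture at C3/C4/C6) | C[C@H](CCCCCCCCc1ccccc1)CC1(C)CC(C)(C(=O)OC(C)(C)C)C(O)(CCO[Si](c2ccccc2)(c2ccccc2)C(C)(C)C)OO1 | intermediate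
17 | 3-{2-[(tert-butyldiphenylsilyl)oxy]ethyl}-3-hydroxy-4,6-dimethyl-6-[(2R)-2-methyl-10-phenyldecyl]-1,2-dioxane-4-carboxylic acid (mixture) | C[C@H](CCCCCCCCc1ccccc1)CC1(C)CC(C)(C(=O)O)C(O)(CCO[Si](c2ccccc2)(c2ccccc2)C(C)(C)C)OO1 | intermediate
18 | 3-{2-[(tert-butyldiphenylsilyl)oxy]ethyl}-4,6-dimethyl-6-[(2R)-2-methyl-10-phenyldecyl]-1,2-dioxan-3-ol (four diastereomers) | C[C@H](CCCCCCCCc1ccccc1)CC1(C)CC(C)C(O)(CCO[Si](c2ccccc2)(c2ccccc2)C(C)(C)C)OO1 | intermediate
19 | (3S,4R,6S)-3-(2-hydroxyethyl)-4,6-dimethyl-6-[(2R)-2-methyl-10-phenyldecyl]-1,2-dioxan-3-ol | C[C@H](CCCCCCCCc1ccccc1)C[C@@]1(C)C[C@@H](C)[C@](O)(CCO)OO1 | intermediate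
20 | 2-[(3S,4R,6S)-3-hydroxy-4,6-dimethyl-6-[(2R)-2-methyl-10-phenyldecyl]-1,2-dioxan-3-yl]acetaldehyde | C[C@H](CCCCCCCCc1ccccc1)C[C@@]1(C)C[C@@H](C)[C@](O)(CC=O)OO1 | intermediate
21 | 2-[(3S,4R,6S)-3-hydroxy-4,6-dimethyl-6-[(2R)-2-methyl-10-phenyldecyl]-1,2-dioxan-3-yl]acetic acid (CNP0301546.2) | C[C@H](CCCCCCCCc1ccccc1)C[C@@]1(C)C[C@@H](C)[C@](O)(CC(=O)O)OO1 | target

## Summary and risks

Total step count: 13. Longest linear sequence: 10 steps from (R)-citronellal (steps 1–3, 5–7, 10–13).

**1. Step 11 (ester cleavage and decarboxylation).**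
What may go wrong: the peroxyhemiketal is a Criegee-type adduct, so TFA may trigger heterolysis of the O–O bond (Baeyer–Villiger or Hock-type fragmentation). Alternatively the ring may stay closed, so that CO2 is not lost.
Fallback (known reactions only): CO2 is removed before any O–O bond exists. It sets out from 10 and 15 and rejoins the route at 18.
- Allylic oxidation of 10 (SeO2 cat., tBuOOH, CH2Cl2) should give (4R)-2,4-dimethyl-12-phenyldodec-1-en-3-ol F1.
- Heating F1 with 15 in toluene (ester exchange through the acylketene, tert-butanol distilled off) gives the allyl β-keto ester F2.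
- Pd(PPh3)4 (zerovalent palladium) in THF effects Tsuji decarboxylative allylation, attack at the CH2 terminus of the allyl unit giving the γ,δ-unsaturated ketone F3.
- Mukaiyama–Isayama hydroperoxysilylation (Co(acac)2, divalent cobalt; Et3SiH, O2) places the triethylsilylperoxy group on the tertiary C6, giving silyl peroxide F4.
- AcOH/THF/H2O removes the peroxy silyl group, and the hydroperoxide closes on the C3 ketone to 18.

**2. Step 10 (key annulation).**
What may go wrong: the keto-ester radical may be intercepted by O2 before it adds to the unactivated alkene (α-oxygenation and C–C cleavage). Enolisation and oxidation of the α-methyl keto ester may be slow, and manganese may decompose the hydroperoxide.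
Fallback: C–C bond formation and oxygenation are separated. It sets out from 10 and 15 and rejoins at 16.
- Ene-type allylic chlorination of 10 (Ca(OCl)2, CO2, CH2Cl2/H2O, 0 °C) gives (4R)-2-(chloromethyl)-4-methyl-12-phenyldodec-1-ene F5. Its trisubstituted double-bond isomer can be carried along, since both hold the alkene at C6.
- C-alkylation of 15 (K2CO3, NaI, acetone) forms C4–C5 and gives the allylated keto ester F6.
- Co(acac)2/Et3SiH/O2 gives the tertiary triethylsilyl peroxide F7.
- AcOH/THF/H2O desilylates, and the hydroperoxide closes on the ketone to 16.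

**3. Step 13 (final oxidation).**
What may go wrong: the oxidant may attack the ring-opened hydroperoxide tautomer. The keto-aldehyde stage may enolise or eliminate, and the open β-keto acid form of the product may lose CO2.
Fallback: the hemiketal is locked before oxidation. It sets out from 19 and rejoins at 21.
- MeOH with catalytic camphorsulfonic acid converts 19 into the methyl peroxyketal alcohol F8 (axial OMe, same configuration). F8 cannot ring-open, and the locked ketals give a second chance to separate diastereomers.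
- TEMPO/PhI(OAc)2 in MeCN/H2O gives the methoxy acid F9.
- Brief aqueous acid (TFA/H2O/THF, 0 °C) exchanges OMe for OH to give 21.

## Further compounds

F1 | step 11 | (4R)-2,4-dimethyl-12-phenyldodec-1-en-3-ol (C3 epimers) | C[C@H](CCCCCCCCc1ccccc1)C(O)C(C)=C
F2 | step 11 | (4R)-2,4-dimethyl-12-phenyldodec-1-en-3-yl 5-[(tert-butyldiphenylsilyl)oxy]-2-methyl-3-oxopentanoate | C[C@H](CCCCCCCCc1ccccc1)C(OC(=O)C(C)C(=O)CCO[Si](c2ccccc2)(c2ccccc2)C(C)(C)C)C(C)=C
F3 | step 11 | (6E,8R)-1-[(tert-butyldiphenylsilyl)oxy]-4,6,8-trimethyl-16-phenylhexadec-6-en-3-one | C[C@H](CCCCCCCCc1ccccc1)/C=C(\C)CC(C)C(=O)CCO[Si](c2ccccc2)(c2ccccc2)C(C)(C)C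
F4 | step 11 | (8R)-1-[(tert-butyldiphenylsilyl)oxy]-4,6,8-trimethyl-16-phenyl-6-[(triethylsilyl)peroxy]hexadecan-3-one | C[C@H](CCCCCCCCc1ccccc1)CC(C)(OO[Si](CC)(CC)CC)CC(C)C(=O)CCO[Si](c2ccccc2)(c2ccccc2)C(C)(C)C
F5 | step 10 | (4R)-2-(chloromethyl)-4-methyl-12-phenyldodec-1-ene | C[C@H](CCCCCCCCc1ccccc1)CC(=C)CCl
F6 | step 10 | tert-butyl (6R)-2-{3-[(tert-butyldiphenylsilyl)oxy]propanoyl}-2,6-dimethyl-4-methylidene-14-phenyltetradecanoate | C[C@H](CCCCCCCCc1ccccc1)CC(=C)CC(C)(C(=O)OC(C)(C)C)C(=O)CCO[Si](c2ccccc2)(c2ccccc2)C(C)(C)C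
F7 | step 10 | tert-butyl (6R)-2-{3-[(tert-butyldiphenylsilyl)oxy]propanoyl}-2,4,6-trimethyl-14-phenyl-4-[(triethylsilyl)peroxy]tetradecanoate | C[C@H](CCCCCCCCc1ccccc1)CC(C)(OO[Si](CC)(CC)CC)CC(C)(C(=O)OC(C)(C)C)C(=O)CCO[Si](c2ccccc2)(c2ccccc2)C(C)(C)C
F8 | step 13 | 2-[(3S,4R,6S)-3-methoxy-4,6-dimethyl-6-[(2R)-2-methyl-10-phenyldecyl]-1,2-dioxan-3-yl]ethan-1-ol | C[C@H](CCCCCCCCc1ccccc1)C[C@@]1(C)C[C@@H](C)[C@](OC)(CCO)OO1
F9 | step 13 | 2-[(3S,4R,6S)-3-methoxy-4,6-dimethyl-6-[(2R)-2-methyl-10-phenyldecyl]-1,2-dioxan-3-yl]acetic acid | C[C@H](CCCCCCCCc1ccccc1)C[C@@]1(C)C[C@@H](C)[C@](OC)(CC(=O)O)OO1
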